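**Plan**
- Enabling feature: the benzene ring (C4a, C5, C6, C7, C8, C8a) carries oxygen on C5, C7 and C8a, so it is a folded 1,3,5-tricarbonyl chain, and the oxygen on C8a is also O1 of the pyranone ring (O1, C2, C3, C4, C4a, C8a).
- Retrosynthesis: cut the C6–prenyl bond and the ester methyl, then the C4a–C5 bond of the arene (Claisen), which unfolds the arene into a chiral 2,3-dimethyldihydropyranone carrying a β-keto methyl ester arm. Then cut O1–C8a (cyclodehydration of a δ-hydroxy-β-diketone), C4–C4a and C8–C8a (two Claisen acylations) and C6–C7 (malonate homologation).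
- Forward: the chain is joined in the order C6–C7, C8–C8a, C4–C4a; the pyranone ring closes first, the carbocycle second; esterification and prenylation at C6 finish the synthesis.
- Stereochemistry: C2 comes from methyl (S)-3-hydroxybutanoate, C3 from Fráter–Seebach anti-methylation, and the side-chain centre from enantioselective alcoholysis of 3-propylglutaric anhydride. The key step forms no stereocentre and never breaks the O1–C2 bond.
- The side-chain carboxyl is carried as the free acid, a carboxylate under every basic step, so it can neither act as an acyl acceptor nor be enolised β to the 1,3-dicarbonyl carbon (which would open a retro-Michael path).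

Key step: step 10

Assumption: the quinine-derived thiourea of step 4 is assumed to deliver the (R)-half-ester 6; should the sense of induction on this substrate be the opposite, the pseudoenantiomeric quinidine-derived catalyst takes its place and nothing else changes.

**Route**

Step 1
Reactants: 1 methyl (3S)-3-hydroxybutanoate
Product: 2 methyl (2S,3S)-3-hydroxy-2-methylbutanoate
Conditions: LDA (2.2 equiv), THF, −78 → −20 °C; MeI, DMPU, −78 → 0 °C; aq. NH4Cl
Reagents that add atoms: iodomethane, CI
Why: Fráter–Seebach alkylation, in which the rigid lithium alkoxide–enolate chelate is methylated on the face away from the C3 methyl group, setting C2 anti to the existing centre (2S,3S).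

Step 2
Reactants: 2 methyl (2S,3S)-3-hydroxy-2-methylbutanoate
Product: 3 methyl (2S,3S)-3-[(tert-butyldimethylsilyl)oxy]-2-methylbutanoate
Conditions: TBSCl, imidazole, DMF, rt
Reagents that add atoms: tert-butyl(chloro)dimethylsilane, CC(C)(C)[Si](C)(C)Cl
Why: Standard silylation of a secondary alcohol, so that no alkoxide interferes with the later polyanion acylation.

Step 3
Reactants: 3 methyl (2S,3S)-3-[(tert-butyldimethylsilyl)oxy]-2-methylbutanoate
Product: 4 (2S,3S)-3-[(tert-butyldimethylsilyl)oxy]-N-methoxy-N,2-dimethylbutanamide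
Conditions: MeNHOMe·HCl, i-PrMgCl, THF, −20 → 0 °C
Reagents that add atoms: N,O-dimethylhydroxylamine hydrochloride, CNOC.Cl
Why: Direct ester-to-Weinreb amide exchange with the chloromagnesium amide, which should proceed without enolising the α-centre and gives an acyl donor whose chelated adduct survives until work-up.

Step 4
Reactants: 5 3-propylglutaric anhydride
Product: 6 (3R)-3-[2-(benzyloxy)-2-oxoethyl]hexanoic acid
Conditions: BnOH (3 equiv), 9-amino-9-deoxy-epi-quinine 3,5-bis(trifluoromethyl)phenyl thiourea (10 mol%), MTBE, −20 °C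
Reagents that add atoms: benzyl alcohol, OCc1ccccc1
Why: Catalytic enantioselective alcoholysis of a prochiral cyclic anhydride, in which the bifunctional cinchona catalyst activates one of the two enantiotopic carbonyl groups by hydrogen bonding and delivers the alcohol by general base catalysis, setting the only stereocentre of this fragment.

Step 5
Reactants: 6 (3R)-3-[2-(benzyloxy)-2-oxoethyl]hexanoic acid
Product: 8 7-benzyl 1-methyl (5R)-3-oxo-5-propylheptanedioate, via acyl imidazolide 7 (not isolated)
Conditions: CDI, THF, rt; then MeO2CCH2CO2K, MgCl2, Et3N, MeCN, rt → 45 °C; 1 M HCl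
Reagents that add atoms: potassium methyl malonate, [K+].[O-]C(=O)CC(=O)OC
Why: Masamune–Brooks homologation, in which the acyl imidazolide acylates the magnesium enolate of the malonate half-ester and decarboxylation gives the β-keto methyl ester under conditions too mild for Dieckmann closure onto the benzyl ester.

Step 6
Reactants: 8 7-benzyl 1-methyl (5R)-3-oxo-5-propylheptanedioate
Product: 9 (3R)-7-methoxy-5,7-dioxo-3-propylheptanoic acid
Conditions: H2 (1 atm), Pd/C (10 wt% Pd), EtOAc, rt
Reagents that add atoms: none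
Why: Hydrogenolysis of the benzyl ester frees the side-chain acid, which from here on is a carboxylate in every basic step and so is neither an acyl acceptor nor readily enolised.

Step 7
Reactants: 9 (3R)-7-methoxy-5,7-dioxo-3-propylheptanoic acid
Product: 10 (3S)-4-acetyl-7-methoxy-5,7-dioxo-3-propylheptanoic acid
Conditions: LDA (3.1 equiv), THF, −78 → 0 °C; MeC(O)N(OMe)Me, −78 → −20 °C; aq. HCl to pH 3
Reagents that add atoms: N-methoxy-N-methylacetamide, CC(=O)N(C)OC
Why: Claisen acylation of a β-keto ester dianion (a trianion counting the carboxylate) at its γ-carbon, the most basic site, by a Weinreb amide; the new C4 centre is an enolisable 1,3-diketone carbon of no consequence.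

Step 8
Reactants: 10 (3S)-4-acetyl-7-methoxy-5,7-dioxo-3-propylheptanoic acid; 4 (2S,3S)-3-[(tert-butyldimethylsilyl)oxy]-N-methoxy-N,2-dimethylbutanamide
Product: 11 (3S,8S,9S)-9-[(tert-butyldimethylsilyl)oxy]-4-(3-methoxy-3-oxopropanoyl)-8-methyl-5,7-dioxo-3-propyldecanoic acid
Conditions: LDA (4.1 equiv), THF, −78 → 0 °C; 4, −78 → −20 °C; cold aq. HCl to pH 3
Reagents that add atoms: none
Why: Terminal Claisen acylation of a 3,5-diketo ester polyanion, in which the last-formed carbanion on the acetyl methyl group attacks the Weinreb amide and the chelated adduct keeps the α-centre of 4 from enolising.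

Step 9
Reactants: 11 (3S,8S,9S)-9-[(tert-butyldimethylsilyl)oxy]-4-(3-methoxy-3-oxopropanoyl)-8-methyl-5,7-dioxo-3-propyldecanoic acid
Product: 13 (3S)-4-[(2S,3S)-2,3-dimethyl-4-oxo-3,4-dihydro-2H-pyran-6-yl]-7-methoxy-5,7-dioxo-3-propylheptanoic acid, via hydroxy triketo ester acid 12 (not isolated)
Conditions: aq. HF (48%), MeCN, 0 °C → rt; then TsOH·H2O (cat.), CH2Cl2, rt
Reagents that add atoms: none
Why: Acid removes the silyl ether, the freed C9 hydroxyl adds to the C5 ketone as a six-membered hemiketal and loss of water gives the vinylogous ester (standard cyclodehydration of δ-hydroxy-β-diketones); the carbinol C–O bond is never broken, so both ring stereocentres are carried over.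

Step 10
Reactants: 13 (3S)-4-[(2S,3S)-2,3-dimethyl-4-oxo-3,4-dihydro-2H-pyran-6-yl]-7-methoxy-5,7-dioxo-3-propylheptanoic acid
Product: 14 (3S)-3-[(2S,3S)-5,7-dihydroxy-2,3-dimethyl-4-oxo-3,4-dihydro-2H-1-benzopyran-8-yl]hexanoic acid
Conditions: Mg(OMe)2 (6 equiv), MeOH, rt → 45 °C; then cold 1 M HCl
Reagents that add atoms: none
Why: Proposed new method: Mg(OMe)2 turns 13 into a magnesium carboxylate/bis-enolate in which the C4–H of the heptanoate (future C8, flanked by the C5 ketone and by C6 of the vinylogous ester) is removed, and the resulting extended enolate attacks the methyl ester carbonyl through its α-carbon, C5 of the pyranone (future C4a); loss of methoxide and two enolisations give the aromatic ring. The closest known reaction type is the Mg(OMe)2-mediated Claisen-mode cyclisation of open-chain 3,5,7-triketo esters and of pyranone-masked tetraketides to acylphloroglucinols, combined with the usual α-reactivity of extended enolates of vinylogous esters. The carbocycle (C4a, C5, C6, C7, C8, C8a) closes in the 6-(enolexo)-exo-trig mode. No stereocentre is formed, and since the O1–C2 bond stays intact and the pyranone already fixes O1 on C8a, no choice between phenols arises and the side chain sits on C8 by construction. The step needs C-acylation at the methyl ester in preference to deprotonation at C3 of the pyranone (ring opening by β-elimination, loss of C2) and to closures onto the side chain; the first is secured by the far higher acidity of the two 1,3-dicarbonyl sites under this mild base, the second by the side-chain carboxyl being a magnesium carboxylate that cannot accept an acyl transfer. The aldol alternative (ester α-carbon onto the pyranone C4 carbonyl) would give a bridged bicycle and is therefore not open.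

Step 11
Reactants: 14 (3S)-3-[(2S,3S)-5,7-dihydroxy-2,3-dimethyl-4-oxo-3,4-dihydro-2H-1-benzopyran-8-yl]hexanoic acid
Product: 15 methyl (3S)-3-[(2S,3S)-5,7-dihydroxy-2,3-dimethyl-4-oxo-3,4-dihydro-2H-1-benzopyran-8-yl]hexanoate
Conditions: MeOH, H2SO4 (cat.), rt
Reagents that add atoms: methanol, CO
Why: Fischer esterification of the aliphatic acid, which leaves the phenols untouched and, with methanol as solvent, also reopens any dihydrocoumarin formed between the C7 hydroxyl and the side-chain carboxyl.

Step 12
Reactants: 15 methyl (3S)-3-[(2S,3S)-5,7-dihydroxy-2,3-dimethyl-4-oxo-3,4-dihydro-2H-1-benzopyran-8-yl]hexanoate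
Product: 16 methyl (3S)-3-[(2S,3S)-5,7-dihydroxy-2,3-dimethyl-6-(3-methylbut-2-en-1-yl)-4-oxo-3,4-dihydro-2H-1-benzopyran-8-yl]hexanoate
Conditions: prenyl bromide (1.2 equiv), NaOMe (2.2 equiv), MeOH, 0 °C → rt
Reagents that add atoms: 1-bromo-3-methylbut-2-ene, CC(C)=CCBr
Why: C-alkylation of a phloroglucinol-type phenoxide in a protic solvent, the standard way to prenylate acylphloroglucinols; C6 is the only unsubstituted ring carbon and lies between two oxygen-bearing carbons.

**Compound list**
1 | methyl (3S)-3-hydroxybutanoate | C[C@H](O)CC(=O)OC | starting material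
2 | methyl (2S,3S)-3-hydroxy-2-methylbutanoate | C[C@H](O)[C@H](C)C(=O)OC | intermediate
3 | methyl (2S,3S)-3-[(tert-butyldimethylsilyl)oxy]-2-methylbutanoate | C[C@H](O[Si](C)(C)C(C)(C)C)[C@H](C)C(=O)OC | intermediate
4 | (2S,3S)-3-[(tert-butyldimethylsilyl)oxy]-N-methoxy-N,2-dimethylbutanamide | C[C@H](O[Si](C)(C)C(C)(C)C)[C@H](C)C(=O)N(C)OC | intermediate
5 | 3-propylglutaric anhydride (4-propyloxane-2,6-dione) | CCCC1CC(=O)OC(=O)C1 | starting material
6 | (3R)-3-[2-(benzyloxy)-2-oxoethyl]hexanoic acid | CCC[C@H](CC(=O)O)CC(=O)OCc1ccccc1 | intermediate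
7 | benzyl (3R)-3-[2-(1H-imidazol-1-yl)-2-oxoethyl]hexanoate | CCC[C@H](CC(=O)n1ccnc1)CC(=O)OCc1ccccc1 | intermediate (not isolated)
8 | 7-benzyl 1-methyl (5R)-3-oxo-5-propylheptanedioate | CCC[C@H](CC(=O)CC(=O)OC)CC(=O)OCc1ccccc1 | intermediate
9 | (3R)-7-methoxy-5,7-dioxo-3-propylheptanoic acid | CCC[C@H](CC(=O)CC(=O)OC)CC(=O)O | intermediate
10 | (3S)-4-acetyl-7-methoxy-5,7-dioxo-3-propylheptanoic acid (C4 epimers) | CCC[C@H](C(C(C)=O)C(=O)CC(=O)OC)CC(=O)O | intermediate
11 | (3S,8S,9S)-9-[(tert-butyldimethylsilyl)oxy]-4-(3-methoxy-3-oxopropanoyl)-8-methyl-5,7-dioxo-3-propyldecanoic acid (C4 epimers) | CCC[C@H](C(C(=O)CC(=O)OC)C(=O)CC(=O)[C@@H](C)[C@H](C)O[Si](C)(C)C(C)(C)C)CC(=O)O | intermediate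
12 | (3S,8S,9S)-9-hydroxy-4-(3-methoxy-3-oxopropanoyl)-8-methyl-5,7-dioxo-3-propyldecanoic acid (C4 epimers) | CCC[C@H](C(C(=O)CC(=O)OC)C(=O)CC(=O)[C@@H](C)[C@H](C)O)CC(=O)O | intermediate (not isolated)
13 | (3S)-4-[(2S,3S)-2,3-dimethyl-4-oxo-3,4-dihydro-2H-pyran-6-yl]-7-methoxy-5,7-dioxo-3-propylheptanoic acid (C4 epimers) | C[C@@H]1OC(=CC(=O)[C@H]1C)C(C(=O)CC(=O)OC)[C@@H](CCC)CC(=O)O | intermediate
14 | (3S)-3-[(2S,3S)-5,7-dihydroxy-2,3-dimethyl-4-oxo-3,4-dihydro-2H-1-benzopyran-8-yl]hexanoic acid | CCC[C@@H](CC(=O)O)c1c(O)cc(O)c2c1O[C@@H](C)[C@H](C)C2=O | intermediate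
15 | methyl (3S)-3-[(2S,3S)-5,7-dihydroxy-2,3-dimethyl-4-oxo-3,4-dihydro-2H-1-benzopyran-8-yl]hexanoate | CCC[C@@H](CC(=O)OC)c1c(O)cc(O)c2c1O[C@@H](C)[C@H](C)C2=O | intermediate
16 | methyl (3S)-3-[(2S,3S)-5,7-dihydroxy-2,3-dimethyl-6-(3-methylbut-2-en-1-yl)-4-oxo-3,4-dihydro-2H-1-benzopyran-8-yl]hexanoate (CNP0068017.3) | CCC[C@@H](CC(=O)OC)c1c(O)c(CC=C(C)C)c(O)c2c1O[C@@H](C)[C@H](C)C2=O | target

**Count**
Total steps: 12. Longest linear sequence: 9 steps (5 → 16, steps 4 to 12); the three-step branch 1 → 4 joins at step 8.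

**Steps most likely to fail**

1. Step 10. The first enolate to form, that of the β-keto ester, may hold the ester carbonyl in a magnesium chelate and switch it off as an acyl acceptor. That leaves time for retro-Claisen cleavage of the 1,3-dicarbonyl by methoxide, or for ring opening of the pyranone through deprotonation at C3, which would scramble C2 and C3. The fallback sets out from 6 and comes back at 14; it makes the closure thermal and neutral by exchanging the methyl ester for a tert-butyl ester, a documented source of α-oxoketenes. Homologation of 6 through 7 as in step 5, but with potassium tert-butyl malonate, should give 7-benzyl 1-tert-butyl (5R)-3-oxo-5-propylheptanedioate F1. Hydrogenolysis as in step 6 gives (3R)-7-tert-butoxy-5,7-dioxo-3-propylheptanoic acid F2, and acetylation as in step 7 gives (3S)-4-acetyl-7-tert-butoxy-5,7-dioxo-3-propylheptanoic acid F3. Acylation with 4 as in step 8 gives (3S,8S,9S)-4-(3-tert-butoxy-3-oxopropanoyl)-9-[(tert-butyldimethylsilyl)oxy]-8-methyl-5,7-dioxo-3-propyldecanoic acid F4, and aq. HF in MeCN as in step 9 gives (3S)-7-tert-butoxy-4-[(2S,3S)-2,3-dimethyl-4-oxo-3,4-dihydro-2H-pyran-6-yl]-5,7-dioxo-3-propylheptanoic acid F5. Heating F5 in toluene at 110 °C under high dilution expels tert-butanol. The α-oxoketene is then attacked at its ketene carbon by C5 of the pyranone (the normal polarity of α-oxoketene/enol ether reactions) or, as the dienylketene formed on enolisation of the neighbouring ketone, closes by 6π-electrocyclisation; tautomerisation gives 14. Thermal generation of α-oxoketenes from tert-butyl β-keto esters, their capture by enol ether carbons and the electrocyclisation of dienylketenes to phenols are each established reaction types, though their combination on this substrate has no direct precedent.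

2. Step 8. The fourth deprotonation may be incomplete, and the terminal carbanion may be quenched by proton transfer from the α-position of the hindered amide 4 or may close onto the methyl ester before it is acylated. The fallback sets out from 10, with 3 as the source of the C2–C3 unit, and comes back at 11; aldol addition and oxidation replace the Claisen acylation. Reduction of 3 with i-Bu2AlH in CH2Cl2 at −78 °C gives (2S,3S)-3-[(tert-butyldimethylsilyl)oxy]-2-methylbutanal F6, which should react with the polyanion of 10 at −78 °C far faster than the amide. The aldol product is (3S,8R,9S)-9-[(tert-butyldimethylsilyl)oxy]-7-hydroxy-4-(3-methoxy-3-oxopropanoyl)-8-methyl-5-oxo-3-propyldecanoic acid F7, a mixture of C7 epimers (the descriptor at C8 changes only because the priorities change). Oxidation of the carbinol with DMP in CH2Cl2 gives 11.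

3. Step 12. O-Alkylation at the C7 oxygen, dearomatising C-alkylation at the already substituted C8 and double alkylation compete with attack at C6. The fallback sets out from 15 and comes back at 16; the prenyl group is delivered intramolecularly. O-Alkylation of the more acidic, non-chelated C7 hydroxyl with 3-chloro-3-methylbut-1-yne (CuCl2 cat., DBU, MeCN, 0 °C) gives methyl (3S)-3-[(2S,3S)-5-hydroxy-2,3-dimethyl-7-[(2-methylbut-3-yn-2-yl)oxy]-4-oxo-3,4-dihydro-2H-1-benzopyran-8-yl]hexanoate F8. Semihydrogenation (H2, Pd/CaCO3 poisoned with Pb(OAc)2, quinoline, EtOAc) gives methyl (3S)-3-[(2S,3S)-5-hydroxy-2,3-dimethyl-7-[(2-methylbut-3-en-2-yl)oxy]-4-oxo-3,4-dihydro-2H-1-benzopyran-8-yl]hexanoate F9. Heating F9 in N,N-diethylaniline at 130 °C brings about the aromatic Claisen rearrangement, which delivers the 3-methylbut-2-enyl group to C6, the only ortho position that can rearomatise, and gives 16.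

**Further compounds**
F1 | step 10 | 7-benzyl 1-tert-butyl (5R)-3-oxo-5-propylheptanedioate | CCC[C@H](CC(=O)CC(=O)OC(C)(C)C)CC(=O)OCc1ccccc1
F2 | step 10 | (3R)-7-tert-butoxy-5,7-dioxo-3-propylheptanoic acid | CCC[C@H](CC(=O)CC(=O)OC(C)(C)C)CC(=O)O
F3 | step 10 | (3S)-4-acetyl-7-tert-butoxy-5,7-dioxo-3-propylheptanoic acid | CCC[C@H](C(C(C)=O)C(=O)CC(=O)OC(C)(C)C)CC(=O)O
F4 | step 10 | (3S,8S,9S)-4-(3-tert-butoxy-3-oxopropanoyl)-9-[(tert-butyldimethylsilyl)oxy]-8-methyl-5,7-dioxo-3-propyldecanoic acid | CCC[C@H](C(C(=O)CC(=O)OC(C)(C)C)C(=O)CC(=O)[C@@H](C)[C@H](C)O[Si](C)(C)C(C)(C)C)CC(=O)O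
F5 | step 10 | (3S)-7-tert-butoxy-4-[(2S,3S)-2,3-dimethyl-4-oxo-3,4-dihydro-2H-pyran-6-yl]-5,7-dioxo-3-propylheptanoic acid | C[C@@H]1OC(=CC(=O)[C@H]1C)C(C(=O)CC(=O)OC(C)(C)C)[C@@H](CCC)CC(=O)O
F6 | step 8 | (2S,3S)-3-[(tert-butyldimethylsilyl)oxy]-2-methylbutanal | C[C@H](O[Si](C)(C)C(C)(C)C)[C@H](C)C=O
F7 | step 8 | (3S,8R,9S)-9-[(tert-butyldimethylsilyl)oxy]-7-hydroxy-4-(3-methoxy-3-oxopropanoyl)-8-methyl-5-oxo-3-propyldecanoic acid (C7 epimers) | CCC[C@H](C(C(=O)CC(=O)OC)C(=O)CC(O)[C@@H](C)[C@H](C)O[Si](C)(C)C(C)(C)C)CC(=O)O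
F8 | step 12 | methyl (3S)-3-[(2S,3S)-5-hydroxy-2,3-dimethyl-7-[(2-methylbut-3-yn-2-yl)oxy]-4-oxo-3,4-dihydro-2H-1-benzopyran-8-yl]hexanoate | CCC[C@@H](CC(=O)OC)c1c(OC(C)(C)C#C)cc(O)c2c1O[C@@H](C)[C@H](C)C2=O
F9 | step 12 | methyl (3S)-3-[(2S,3S)-5-hydroxy-2,3-dimethyl-7-[(2-methylbut-3-en-2-yl)oxy]-4-oxo-3,4-dihydro-2H-1-benzopyran-8-yl]hexanoate | CCC[C@@H](CC(=O)OC)c1c(OC(C)(C)C=C)cc(O)c2c1O[C@@H](C)[C@H](C)C2=O
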